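**Retrosynthetic overview**
1. Target ← C4 ketone 19, by hydride delivery to the convex face.
2. 19 ← bis-epoxy cyclohexanol 15, by a one-flask epoxy-alcohol semipinacol ring expansion (six → seven ring, sets C5), 5-exo oxolane closure and acetylation.
3. 15 ← bicyclic ketone 5 + (Z)-alkenyl iodide 11, by organocerium addition and hydroxyl-directed epoxidation.
4. 5 ← dione 4 (mono-methylenation) ← enedione 1 + silylallene 2 (enantioselective cyclopentene annulation); 11 ← bromide 6 + propyne 7 (carbocupration, then Shi epoxidation).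
5. Ring order: cyclopentene onto the six-membered ring (step 1), then seven-membered ring and oxolane together (step 7).

Assumption: 1, 2 and the L-fructose-derived (ent-Shi) ketone are bought as catalogue chemicals; locants in the Why lines follow the name of the compound being discussed.

**Step 1**
Reactants: 1 cyclohex-2-ene-1,4-dione; 2 buta-2,3-dien-2-yl(trimethyl)silane
Product: 4 (3aR,7aR)-3-methyl-3a,5,6,7a-tetrahydro-1H-indene-4,7-dione, via silylated dione 3 (not isolated)
Conditions: (S)-1-(2-methylphenyl)-3,3-diphenyl-tetrahydropyrrolo[1,2-c][1,3,2]oxazaborole (20 mol%), Tf2NH (20 mol%), CH2Cl2, −78 °C; then CF3CO2H, 0 °C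
Reagents that add atoms: none
Why: Proposed new method: a catalytic enantioselective Danheiser-type (trimethylsilyl)cyclopentene annulation, in which the chiral oxazaborolidinium ion binds one carbonyl of 1 and shields one alkene face, the CH2 terminus of 2 adds to the β-carbon to give a β-silyl vinyl cation, 1,2-silyl shift and closure by the boron enolate give the cis-fused ring and release the catalyst (silicon stays on carbon, so turnover is possible), both ring-fusion centres (3aR,7aR) are set here, and CF3CO2H then removes silicon by ipso-protonation without moving the double bond; the closest known reactions are the stoichiometric TiCl4-mediated Danheiser annulation of enones and oxazaborolidinium-catalysed enantioselective Diels–Alder and Mukaiyama–Michael reactions of cyclic enones and enediones.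

**Step 2**
Reactants: 4 (3aR,7aR)-3-methyl-3a,5,6,7a-tetrahydro-1H-indene-4,7-dione
Product: 5 (3aR,7aR)-3-methyl-7-methylidene-1,3a,5,6,7,7a-hexahydro-4H-inden-4-one
Conditions: Ph3PCH3Br (2.4 equiv), KOtBu (2.3 equiv), THF, 0 °C → rt; AcOH quench at −78 °C
Reagents that add atoms: methyltriphenylphosphonium bromide, C[P+](c1ccccc1)(c1ccccc1)c1ccccc1.[Br-]
Why: Wittig methylenation in which the first equivalent of ylide deprotonates the more acidic C3a–H (α to the C4 carbonyl and allylic), so the C4 carbonyl is masked as its dienolate and only the C7 ketone is methylenated, and kinetic α-protonation on quench returns the cis-fused β,γ-unsaturated ketone.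

**Step 3**
Reactants: 6 5-bromo-2-methylpent-2-ene; 7 propyne
Product: 10 (1Z)-1-iodo-2,6-dimethylhepta-1,5-diene, via Grignard reagent 8 (not isolated), via alkenylcopper 9 (not isolated)
Conditions: Mg, THF; CuBr·SMe2, Et2O–Me2S, −45 °C; propyne, −25 °C; I2, −50 → 0 °C
Reagents that add atoms: iodine, II
Why: Normant carbocupration adds the alkyl group and copper syn across propyne (alkyl to the internal carbon), and iodinolysis with retention gives only the Z iodide in which iodine is cis to the chain.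

**Step 4**
Reactants: 10 (1Z)-1-iodo-2,6-dimethylhepta-1,5-diene
Product: 11 (3S)-3-[(3Z)-4-iodo-3-methylbut-3-en-1-yl]-2,2-dimethyloxirane
Conditions: ent-Shi ketone (L-fructose-derived 1,2:4,5-di-O-isopropylidene-β-L-erythro-2,3-hexodiulo-2,6-pyranose, 30 mol%), KHSO5 (as 2KHSO5·KHSO4·K2SO4), K2CO3, Bu4NHSO4, MeCN–CH2(OMe)2–aq. Na2B4O7 buffer, 0 °C
Reagents that add atoms: potassium peroxymonosulfate, [K+].[O-]S(=O)(=O)OO
Why: Shi asymmetric epoxidation, in which the chiral dioxirane attacks the electron-rich trisubstituted alkene (the iodoalkene is deactivated) through the spiro transition state, and the L-fructose-derived ketone gives the (S)-epoxide.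

**Step 5**
Reactants: 11 (3S)-3-[(3Z)-4-iodo-3-methylbut-3-en-1-yl]-2,2-dimethyloxirane; 5 (3aR,7aR)-3-methyl-7-methylidene-1,3a,5,6,7,7a-hexahydro-4H-inden-4-one
Product: 14 (3aR,4S,7aR)-4-{(1Z)-4-[(2S)-3,3-dimethyloxiran-2-yl]-2-methylbut-1-en-1-yl}-3-methyl-7-methylidene-3a,4,5,6,7,7a-hexahydro-1H-inden-4-ol, via alkenyllithium 12 (not isolated), via alkenylcerium dichloride 13 (not isolated)
Conditions: t-BuLi (2.05 equiv), Et2O, −78 °C; CeCl3, THF, −78 °C; then 5, −78 °C; aq. NH4Cl
Reagents that add atoms: none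
Why: Iodine–lithium exchange with retention of alkene geometry, transmetalation to the weakly basic organocerium and 1,2-addition to the enolisable ketone from the convex face (the face of the ring-fusion hydrogens, away from the cyclopentene) give the (4S) carbinol, while the epoxide survives at −78 °C.

**Step 6**
Reactants: 14 (3aR,4S,7aR)-4-{(1Z)-4-[(2S)-3,3-dimethyloxiran-2-yl]-2-methylbut-1-en-1-yl}-3-methyl-7-methylidene-3a,4,5,6,7,7a-hexahydro-1H-inden-4-ol
Product: 15 (3aR,4R,7aR)-4-[(2S,3R)-3-{2-[(2S)-3,3-dimethyloxiran-2-yl]ethyl}-3-methyloxiran-2-yl]-3-methyl-7-methylidene-3a,4,5,6,7,7a-hexahydro-1H-inden-4-ol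
Conditions: VO(acac)2 (5 mol%), t-BuOOH (1.3 equiv), CH2Cl2, 0 °C
Reagents that add atoms: tert-butyl hydroperoxide, CC(C)(C)OO
Why: Hydroxyl-directed vanadium-catalysed epoxidation reacts at the allylic alkene far faster than at the homoallylic ring alkene or the exocyclic methylene, and allylic 1,3-strain from the Z substituent puts the smaller ring CH2 (C5) rather than the ring-fusion CH (C3a) in the crowded out-of-plane position, so oxygen is delivered to the face that gives the (2S,3R)-oxirane.

**Step 7**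
Reactants: 15 (3aR,4R,7aR)-4-[(2S,3R)-3-{2-[(2S)-3,3-dimethyloxiran-2-yl]ethyl}-3-methyloxiran-2-yl]-3-methyl-7-methylidene-3a,4,5,6,7,7a-hexahydro-1H-inden-4-ol
Product: 19 2-[(2R,5R)-5-methyl-5-[(3aR,5S,8aR)-3-methyl-8-methylidene-4-oxo-1,3a,4,5,6,7,8,8a-octahydroazulen-5-yl]oxolan-2-yl]propan-2-yl acetate, via aluminium alkoxide 16 (not isolated), via ring-expanded aluminium aldolate 17 (not isolated), via oxolane aluminium alkoxide 18 (not isolated)
Conditions: Me2AlCl (1.1 equiv), CH2Cl2, −78 → 0 °C; then pyridine, DMAP, Ac2O, 0 °C → rt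
Reagents that add atoms: acetic anhydride, CC(=O)OC(C)=O
Why: Epoxy-alcohol semipinacol rearrangement (1,2-alkyl shift with ring expansion) in the five-membered aluminium chelate, where the C4–C5 ring bond lies anti-periplanar to the breaking oxirane C–O bond and migrates with inversion to set the new C5 centre (the rotamer that would let C3a migrate holds the side chain gauche to both ring carbons), after which the freed tertiary aluminium alkoxide opens the second epoxide 5-exo with inversion to give the trans-2,5-oxolane and Ac2O/DMAP caps the resulting tertiary alkoxide while C4 is still a ketone.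

**Step 8**
Reactants: 19 2-[(2R,5R)-5-methyl-5-[(3aR,5S,8aR)-3-methyl-8-methylidene-4-oxo-1,3a,4,5,6,7,8,8a-octahydroazulen-5-yl]oxolan-2-yl]propan-2-yl acetate
Product: 20 2-[(2R,5R)-5-[(3aR,4S,5R,8aR)-4-hydroxy-3-methyl-8-methylidene-1,3a,4,5,6,7,8,8a-octahydroazulen-5-yl]-5-methyloxolan-2-yl]propan-2-yl acetate
Conditions: LiBH(s-Bu)3, THF, −78 °C; aq. NH4Cl
Reagents that add atoms: none
Why: Diastereoselective ketone reduction in which the bulky hydride attacks the convex α-face, opposite both the cyclopentene ring and the C5 side chain, to give the (4S) alcohol, and the hindered tertiary acetate is untouched at −78 °C.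

**Compound list**
1 | cyclohex-2-ene-1,4-dione | O=C1C=CC(=O)CC1 | starting material
2 | buta-2,3-dien-2-yl(trimethyl)silane (1-methyl-1-(trimethylsilyl)allene) | C=C=C(C)[Si](C)(C)C | starting material
3 | (3aR,7aR)-3-methyl-2-(trimethylsilyl)-3a,5,6,7a-tetrahydro-1H-indene-4,7-dione | O=C1CCC(=O)[C@H]2C(C)=C([Si](C)(C)C)C[C@@H]12 | intermediate
4 | (3aR,7aR)-3-methyl-3a,5,6,7a-tetrahydro-1H-indene-4,7-dione | O=C1CCC(=O)[C@H]2C(C)=CC[C@@H]12 | intermediate
5 | (3aR,7aR)-3-methyl-7-methylidene-1,3a,5,6,7,7a-hexahydro-4H-inden-4-one | C=C1CCC(=O)[C@H]2C(C)=CC[C@@H]12 | intermediate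
6 | 5-bromo-2-methylpent-2-ene | CC(C)=CCCBr | starting material
7 | propyne | CC#C | starting material
8 | (4-methylpent-3-en-1-yl)magnesium bromide | CC(C)=CCC[Mg]Br | intermediate
9 | [(1Z)-2,6-dimethylhepta-1,5-dien-1-yl]copper | [Cu]/C=C(/C)CCC=C(C)C | intermediate
10 | (1Z)-1-iodo-2,6-dimethylhepta-1,5-diene | I/C=C(/C)CCC=C(C)C | intermediate
11 | (3S)-3-[(3Z)-4-iodo-3-methylbut-3-en-1-yl]-2,2-dimethyloxirane | I/C=C(/C)CC[C@@H]1OC1(C)C | intermediate
12 | [(1Z)-4-[(2S)-3,3-dimethyloxiran-2-yl]-2-methylbut-1-en-1-yl]lithium | [Li]/C=C(/C)CC[C@@H]1OC1(C)C | intermediate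
13 | dichloro[(1Z)-4-[(2S)-3,3-dimethyloxiran-2-yl]-2-methylbut-1-en-1-yl]cerium | Cl[Ce](Cl)/C=C(/C)CC[C@@H]1OC1(C)C | intermediate
14 | (3aR,4S,7aR)-4-{(1Z)-4-[(2S)-3,3-dimethyloxiran-2-yl]-2-methylbut-1-en-1-yl}-3-methyl-7-methylidene-3a,4,5,6,7,7a-hexahydro-1H-inden-4-ol | C=C1CC[C@](O)(/C=C(/C)CC[C@@H]3OC3(C)C)[C@H]2C(C)=CC[C@@H]12 | intermediate
15 | (3aR,4R,7aR)-4-[(2S,3R)-3-{2-[(2S)-3,3-dimethyloxiran-2-yl]ethyl}-3-methyloxiran-2-yl]-3-methyl-7-methylidene-3a,4,5,6,7,7a-hexahydro-1H-inden-4-ol | C=C1CC[C@](O)([C@@H]3O[C@]3(C)CC[C@@H]4OC4(C)C)[C@H]2C(C)=CC[C@@H]12 | intermediate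
16 | chloro(methyl)aluminium (3aR,4R,7aR)-4-[(2S,3R)-3-{2-[(2S)-3,3-dimethyloxiran-2-yl]ethyl}-3-methyloxiran-2-yl]-3-methyl-7-methylidene-3a,4,5,6,7,7a-hexahydro-1H-inden-4-olate | C=C1CC[C@](O[Al](C)Cl)([C@@H]3O[C@]3(C)CC[C@@H]4OC4(C)C)[C@H]2C(C)=CC[C@@H]12 | intermediate
17 | chloro(methyl)aluminium (2R)-4-[(2S)-3,3-dimethyloxiran-2-yl]-2-[(3aR,5S,8aR)-3-methyl-8-methylidene-4-oxo-1,3a,4,5,6,7,8,8a-octahydroazulen-5-yl]butan-2-olate | C=C1CC[C@@H]([C@](C)(O[Al](C)Cl)CC[C@@H]3OC3(C)C)C(=O)[C@H]2C(C)=CC[C@@H]12 | intermediate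
18 | chloro(methyl)aluminium 2-[(2R,5R)-5-methyl-5-[(3aR,5S,8aR)-3-methyl-8-methylidene-4-oxo-1,3a,4,5,6,7,8,8a-octahydroazulen-5-yl]oxolan-2-yl]propan-2-olate | C=C1CC[C@@H]([C@@]3(C)CC[C@H](C(C)(C)O[Al](C)Cl)O3)C(=O)[C@H]2C(C)=CC[C@@H]12 | intermediate
19 | 2-[(2R,5R)-5-methyl-5-[(3aR,5S,8aR)-3-methyl-8-methylidene-4-oxo-1,3a,4,5,6,7,8,8a-octahydroazulen-5-yl]oxolan-2-yl]propan-2-yl acetate | C=C1CC[C@@H]([C@@]3(C)CC[C@H](C(C)(C)OC(C)=O)O3)C(=O)[C@H]2C(C)=CC[C@@H]12 | intermediate
20 | 2-[(2R,5R)-5-[(3aR,4S,5R,8aR)-4-hydroxy-3-methyl-8-methylidene-1,3a,4,5,6,7,8,8a-octahydroazulen-5-yl]-5-methyloxolan-2-yl]propan-2-yl acetate | C=C1CC[C@@H]([C@@]2(C)CC[C@H](C(C)(C)OC(C)=O)O2)[C@@H](O)[C@H]2C(C)=CC[C@@H]12 | target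

**Total step count:** 8. **Longest linear sequence:** 6 steps (1, 2, 5, 6, 7, 8; the side-chain branch 3, 4, 5, 6, 7, 8 is equally long).

**Three steps most likely to fail**

Step 1 (the proposed new annulation). The enantioselective, catalytic version has not been shown on a monodentate enedione. Traces of Me3SiNTf2 could catalyse a racemic background reaction, 1 could tautomerise to hydroquinone, and the facial sense of the (S)-catalyst is only predicted (the mirror-image catalyst is used if it proves opposite).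

Step 2 (site-selective mono-methylenation). The in-flask masking of the C4 carbonyl as its dienolate may be incomplete, giving bis-olefination or the wrong mono-olefin. Fallback, setting out from 4 and coming back at 5: soft enolisation with TBSOTf/Et3N at the more acidic allylic C3a–H gives the isolable silyl dienol ether (7aR)-4-[(tert-butyldimethylsilyl)oxy]-3-methyl-1,5,6,7a-tetrahydro-7H-inden-7-one F1. Wittig methylenation of its only free ketone gives tert-butyl(dimethyl){[(7aS)-3-methyl-7-methylidene-5,6,7,7a-tetrahydro-1H-inden-4-yl]oxy}silane F2, and Bu4NF/AcOH at −78 °C (kinetic α-protonation) returns 5.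

Step 7 (ring expansion and cascade). The oxirane may open at its tertiary carbon instead of the carbon next to the carbinol, the allylic ring-fusion carbon may migrate in place of the CH2, or the remote epoxide may rearrange before it is trapped.

**Further compounds**
F1 | step 2 | (7aR)-4-[(tert-butyldimethylsilyl)oxy]-3-methyl-1,5,6,7a-tetrahydro-7H-inden-7-one | O=C1CCC(O[Si](C)(C)C(C)(C)C)=C2C(C)=CC[C@@H]12
F2 | step 2 | tert-butyl(dimethyl){[(7aS)-3-methyl-7-methylidene-5,6,7,7a-tetrahydro-1H-inden-4-yl]oxy}silane | C=C1CCC(O[Si](C)(C)C(C)(C)C)=C2C(C)=CC[C@@H]12
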